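**Plan**
Numbering: chromene O1, C2, C3, C4, C4a, C5–C8, C8a; side chain C1'–C25' counted from C2. The retrosynthesis cuts O1–C2 first, then the C15'=C16' alkene, the C13'–C14' bond, the aryl–allyl bond C4–C4a, and in the tail C16'–C17' and C17'–C18'.
Forward: bis-MOM hydroquinone is geranylgeranylated, the chain end is oxidised at the future C13' and extended by two carbons to the C15' aldehyde. A homogeranyl-substituted ester ylide made from geranyl bromide is joined by Wittig reaction, the ester is reduced and the MOM groups are removed. The only ring, the 2H-pyran, closes last.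
Enabling feature: the ring O1–C2–C3–C4–C4a–C8a is the dehydrogenated, cyclised first isoprene unit (C4, C3, C2, 2-CH3) of a 2-polyprenylhydroquinone, so oxidation at C4 beside the C8a hydroxyl opens an oxa-6π closure.
Stereochemistry: the E alkenes at C3', C7', C11' and C19' come from geranylgeraniol and geranyl bromide. The C15'=C16' geometry (CH2OH trans to C14') comes from the stabilised-ylide Wittig reaction. C2 (S) is set by the active site of the oxidocyclase.

Key step: step 14

Assumption: the C15'=C16' alkene is made exactly as drawn (CH2OH trans to C14', CIP E), and an oxidocyclase variant that accepts the carboxylate-free hydroquinone is taken to be obtainable by screening and directed evolution of a daurichromenic-acid-synthase-type scaffold.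

**Route**

Step 1
Reactants: 1 hydroquinone
Product: 2 1,4-bis(methoxymethoxy)benzene
Conditions: NaH (2.4 equiv), MOMCl (2.4 equiv), THF/DMF, 0 °C → rt
Reagents that add atoms: chloromethyl methyl ether, COCCl
Why: Williamson-type O-alkylation of the bis-phenoxide should give the bis-acetal, which masks the oxidation-prone hydroquinone and later directs ortho-lithiation.

Step 2
Reactants: 3 (2E,6E,10E)-geranylgeraniol
Product: 4 (2E,6E,10E)-geranylgeranyl bromide
Conditions: PBr3 (0.4 equiv), Et2O, –10 °C; used crude
Reagents that add atoms: phosphorus tribromide, BrP(Br)Br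
Why: bromination of a primary allylic alcohol through its phosphite ester with SN2 displacement is the standard way to prenyl bromides and should keep the 2E geometry.

Step 3
Reactants: 2 1,4-bis(methoxymethoxy)benzene; 4 geranylgeranyl bromide
Product: 6 2-[(2E,6E,10E)-geranylgeranyl]-1,4-bis(methoxymethoxy)benzene, via aryllithium 5 (not isolated)
Conditions: n-BuLi (1.1 equiv), TMEDA, THF, 0 °C; then 4 (0.9 equiv), –78 °C → rt
Reagents that add atoms: none
Why: directed ortho-metalation beside an OMOM group (all four ring positions are equivalent) followed by SN2 alkylation at the primary allylic bromide should form the C4–C4a bond with the E alkene intact.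

Step 4
Reactants: 6 2-geranylgeranyl-1,4-bis(methoxymethoxy)benzene
Product: 7 (2E,6E,10E,14E)-16-[2,5-bis(methoxymethoxy)phenyl]-2,6,10,14-tetramethylhexadeca-2,6,10,14-tetraen-1-ol
Conditions: SeO2 (0.2 equiv), t-BuOOH (3 equiv), salicylic acid (0.1 equiv), CH2Cl2, 0 °C → rt, stopped at partial conversion, 6 recycled
Reagents that add atoms: selenium dioxide, O=[Se]=O (catalytic oxygen carrier); tert-butyl hydroperoxide, CC(C)(C)OO (terminal oxidant)
Why: the catalytic Riley allylic oxidation (ene reaction, then [2,3]-sigmatropic shift) should hydroxylate the E-methyl group of the terminal, least hindered trisubstituted alkene, as it does in geranyl, farnesyl and geranylgeranyl derivatives, giving the future C13' as an (E)-allylic alcohol.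

Step 5
Reactants: 7 terminal (E)-allylic alcohol
Product: 8 2-[(2E,6E,10E,14E)-16-bromo-3,7,11,15-tetramethylhexadeca-2,6,10,14-tetraenyl]-1,4-bis(methoxymethoxy)benzene
Conditions: CBr4 (1.3 equiv), PPh3 (1.4 equiv), CH2Cl2, 0 °C
Reagents that add atoms: carbon tetrabromide, BrC(Br)(Br)Br
Why: the Appel reaction should convert the primary allylic alcohol to the bromide under neutral conditions, without allylic transposition and without harm to the MOM acetals.

Step 6
Reactants: 8 terminal allylic bromide
Product: 9 (4E,8E,12E,16E)-18-[2,5-bis(methoxymethoxy)phenyl]-4,8,12,16-tetramethyloctadeca-4,8,12,16-tetraenenitrile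
Conditions: MeCN (5 equiv), n-BuLi (4.5 equiv), THF, –78 °C; then 8, –78 → –30 °C
Reagents that add atoms: acetonitrile, CC#N
Why: SN2 alkylation of lithioacetonitrile, used in excess to suppress double alkylation, at the primary allylic bromide should form C13'–C14' and bring in C14' and C15'.

Step 7
Reactants: 9 nitrile
Product: 11 (4E,8E,12E,16E)-18-[2,5-bis(methoxymethoxy)phenyl]-4,8,12,16-tetramethyloctadeca-4,8,12,16-tetraenal, via aluminated aldimine 10 (not isolated)
Conditions: i-Bu2AlH (1.3 equiv), toluene, –78 °C; then aq. potassium sodium tartrate (KNaC4H4O6) and dilute aq. citric acid, 0 °C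
Reagents that add atoms: water, O
Why: a single hydride transfer to the nitrile should stop at the N-aluminated aldimine, which mild aqueous acid hydrolyses to the aldehyde while the aryl MOM ethers survive.

Step 8
Reactants: 12 geranyl bromide
Product: 13 [(3E)-4,8-dimethylnona-3,7-dienyl] phenyl sulfide (homogeranyl phenyl sulfide)
Conditions: PhSMe (1.2 equiv), n-BuLi (1.15 equiv), DABCO, THF, 0 °C; then 12, –78 °C → rt
Reagents that add atoms: thioanisole, CSc1ccccc1
Why: SN2 alkylation of (phenylthio)methyllithium at the primary allylic bromide should give the one-carbon homologue (future C17') with the E alkene untouched.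

Step 9
Reactants: 13 homogeranyl phenyl sulfide
Product: 15 (3E)-1-iodo-4,8-dimethylnona-3,7-diene (homogeranyl iodide), via sulfonium iodide 14 (not isolated)
Conditions: MeI (excess), NaI, DMF, 75 °C, sealed, dark
Reagents that add atoms: methyl iodide, CI; sodium iodide, [Na+].[I-] (iodide pool)
Why: S-methylation gives a sulfonium salt whose primary homoallylic carbon is displaced by iodide with loss of thioanisole, the established two-stage homologation of allylic halides to homoallylic iodides.

Step 10
Reactants: 15 homogeranyl iodide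
Product: 17 ethyl (5E)-6,10-dimethyl-2-(triphenyl-λ5-phosphanylidene)undeca-5,9-dienoate, via phosphonium iodide 16 (not isolated)
Conditions: Ph3P=CHCO2Et (2.0 equiv), MeCN, 80 °C; precipitated phosphonium salt filtered off, ylide purified on SiO2
Reagents that add atoms: (ethoxycarbonylmethylene)triphenylphosphorane, CCOC(=O)C=P(c1ccccc1)(c1ccccc1)c1ccccc1
Why: C-alkylation of the ester-stabilised ylide by the primary iodide, followed by transylidation with the second equivalent of ylide, should give the α-substituted ylide carrying C16', its ester carbon and the C17'–C25' tail.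

Step 11
Reactants: 11 aldehyde; 17 α-substituted ester ylide
Product: 18 ethyl (2E,6E,10E,14E,18E)-20-[2,5-bis(methoxymethoxy)phenyl]-2-[(3E)-4,8-dimethylnona-3,7-dienyl]-6,10,14,18-tetramethylicosa-2,6,10,14,18-pentaenoate
Conditions: 17 (1.5 equiv), toluene, 90 °C
Reagents that add atoms: none
Why: in the Wittig reaction of an ester-stabilised, α-substituted ylide the reversible oxaphosphetane formation should lead to the (E)-enoate, with the ester trans to C14' and the homogeranyl group cis to it, which is the geometry required at C15'=C16'.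

Step 12
Reactants: 18 enoate
Product: 19 (2E,6E,10E,14E,18E)-20-[2,5-bis(methoxymethoxy)phenyl]-2-[(3E)-4,8-dimethylnona-3,7-dienyl]-6,10,14,18-tetramethylicosa-2,6,10,14,18-pentaen-1-ol
Conditions: i-Bu2AlH (3 equiv), CH2Cl2, –78 → –20 °C; aq. potassium sodium tartrate (KNaC4H4O6)
Reagents that add atoms: none
Why: 1,2-reduction of the conjugated ester by i-Bu2AlH at low temperature should give the primary allylic alcohol without moving the alkene or touching the MOM acetals.

Step 13
Reactants: 19 bis-MOM allylic alcohol
Product: 20 (2E,6E,10E,14E,18E)-20-(2,5-dihydroxyphenyl)-2-[(3E)-4,8-dimethylnona-3,7-dienyl]-6,10,14,18-tetramethylicosa-2,6,10,14,18-pentaen-1-ol (the open hydroquinone)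
Conditions: HCl (0.5 M) in degassed MeOH, 0 °C → rt, Ar; work-up and storage under Ar
Reagents that add atoms: none
Why: acid-catalysed transacetalisation of the two aryl MOM ethers to dimethoxymethane should free the hydroquinone, and dilute acid at or below room temperature is expected to spare the trisubstituted alkenes and the allylic alcohol.

Step 14
Reactants: 20 open hydroquinone
Product: 22 (2S)-2-[(3E,7E,11E,15E,19E)-16-(hydroxymethyl)-4,8,12,20,24-pentamethylpentacosa-3,7,11,15,19,23-hexaenyl]-2-methyl-2H-chromen-6-ol, via ortho-quinone methide 21 (not isolated)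
Conditions: engineered FAD-dependent berberine-bridge-enzyme-like oxidocyclase (daurichromenic acid synthase scaffold), air, catalase, citric acid/Na2HPO4 buffer pH 6.0, 2-hydroxypropyl-β-cyclodextrin, 30 °C, dark; EtOAc extraction, SiO2 chromatography
Reagents that add atoms: none
Why: Proposed new method: the enzyme-bound FAD should accept a hydride from C4, the only CH2 that is benzylic and allylic at once, while an active-site base takes the proton of the C8a hydroxyl, which gives the Z-configured vinylogous ortho-quinone methide 21 (O=C8a–C4a=C4–C3=C2, also the tautomer of the para-quinone, so a path through two-electron oxidation of the hydroquinone and enzyme-bound tautomerisation ends at the same species), and O2 then reoxidises the reduced flavin with release of H2O2. Rotation about the C4–C3 single bond brings O1 over C2, and the 2H-pyran ring (O1, C2, C3, C4, C4a, C8a) closes by a thermally allowed disrotatory oxa-6π electrocyclisation that forms O1–C2, moves the alkene to C3=C4 and restores the arene. The closest known reaction type is chromene formation from ortho-prenylated phenolic acids by berberine-bridge-enzyme-like oxidocyclases (daurichromenic acid synthase, cannabichromenic acid synthase), which has not been shown for a carboxylate-free hydroquinone with a C35 chain, so a suitable variant would have to be found by screening and directed evolution. C2, the only new stereocentre, is controlled by the protein alone: the active site has to hold the oxatriene in one helical sense so that O1 adds to the Si face of C2 and gives S, whereas the free quinone methide would close without facial preference. The step needs oxidation at C4 and at none of the other allylic CH2 groups or the CH2OH, which rests on the hydroquinone head being the only part able to bind beside the flavin and on the ionisable C8a hydroxyl ortho to the C4-bearing carbon; the C6 hydroxyl para to O1 lowers the oxidation potential, and no protecting group is required.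

**Compound list**
1 | hydroquinone (benzene-1,4-diol) | Oc1ccc(O)cc1 | starting material
2 | 1,4-bis(methoxymethoxy)benzene | COCOc1ccc(OCOC)cc1 | intermediate
3 | (2E,6E,10E)-geranylgeraniol | CC(C)=CCC/C(C)=C/CC/C(C)=C/CC/C(C)=C/CO | starting material
4 | (2E,6E,10E)-geranylgeranyl bromide | CC(C)=CCC/C(C)=C/CC/C(C)=C/CC/C(C)=C/CBr | intermediate
5 | 2,5-bis(methoxymethoxy)phenyllithium | [Li]c1cc(OCOC)ccc1OCOC | intermediate
6 | 2-[(2E,6E,10E)-geranylgeranyl]-1,4-bis(methoxymethoxy)benzene | CC(C)=CCC/C(C)=C/CC/C(C)=C/CC/C(C)=C/Cc1cc(OCOC)ccc1OCOC | intermediate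
7 | (2E,6E,10E,14E)-16-[2,5-bis(methoxymethoxy)phenyl]-2,6,10,14-tetramethylhexadeca-2,6,10,14-tetraen-1-ol | OC/C(C)=C/CC/C(C)=C/CC/C(C)=C/CC/C(C)=C/Cc1cc(OCOC)ccc1OCOC | intermediate
8 | 2-[(2E,6E,10E,14E)-16-bromo-3,7,11,15-tetramethylhexadeca-2,6,10,14-tetraenyl]-1,4-bis(methoxymethoxy)benzene | BrC/C(C)=C/CC/C(C)=C/CC/C(C)=C/CC/C(C)=C/Cc1cc(OCOC)ccc1OCOC | intermediate
9 | (4E,8E,12E,16E)-18-[2,5-bis(methoxymethoxy)phenyl]-4,8,12,16-tetramethyloctadeca-4,8,12,16-tetraenenitrile | N#CCC/C(C)=C/CC/C(C)=C/CC/C(C)=C/CC/C(C)=C/Cc1cc(OCOC)ccc1OCOC | intermediate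
10 | N-(diisobutylalumanyl) aldimine of 11 | CC(C)C[Al](CC(C)C)N=CCC/C(C)=C/CC/C(C)=C/CC/C(C)=C/CC/C(C)=C/Cc1cc(OCOC)ccc1OCOC | intermediate
11 | (4E,8E,12E,16E)-18-[2,5-bis(methoxymethoxy)phenyl]-4,8,12,16-tetramethyloctadeca-4,8,12,16-tetraenal | O=CCC/C(C)=C/CC/C(C)=C/CC/C(C)=C/CC/C(C)=C/Cc1cc(OCOC)ccc1OCOC | intermediate
12 | geranyl bromide, (2E)-1-bromo-3,7-dimethylocta-2,6-diene | CC(C)=CCC/C(C)=C/CBr | starting material
13 | [(3E)-4,8-dimethylnona-3,7-dienyl] phenyl sulfide | CC(C)=CCC/C(C)=C/CCSc1ccccc1 | intermediate
14 | [(3E)-4,8-dimethylnona-3,7-dienyl](methyl)phenylsulfonium iodide | CC(C)=CCC/C(C)=C/CC[S+](C)c1ccccc1.[I-] | intermediate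
15 | (3E)-1-iodo-4,8-dimethylnona-3,7-diene | CC(C)=CCC/C(C)=C/CCI | intermediate
16 | [(5E)-1-ethoxy-6,10-dimethyl-1-oxoundeca-5,9-dien-2-yl]triphenylphosphonium iodide | CC(C)=CCC/C(C)=C/CCC(C(=O)OCC)[P+](c1ccccc1)(c1ccccc1)c1ccccc1.[I-] | intermediate
17 | ethyl (5E)-6,10-dimethyl-2-(triphenyl-λ5-phosphanylidene)undeca-5,9-dienoate | CC(C)=CCC/C(C)=C/CCC(C(=O)OCC)=P(c1ccccc1)(c1ccccc1)c1ccccc1 | intermediate
18 | ethyl (2E,6E,10E,14E,18E)-20-[2,5-bis(methoxymethoxy)phenyl]-2-[(3E)-4,8-dimethylnona-3,7-dienyl]-6,10,14,18-tetramethylicosa-2,6,10,14,18-pentaenoate | CC(C)=CCC/C(C)=C/CC/C(=C\CC/C(C)=C/CC/C(C)=C/CC/C(C)=C/CC/C(C)=C/Cc1cc(OCOC)ccc1OCOC)C(=O)OCC | intermediate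
19 | (2E,6E,10E,14E,18E)-20-[2,5-bis(methoxymethoxy)phenyl]-2-[(3E)-4,8-dimethylnona-3,7-dienyl]-6,10,14,18-tetramethylicosa-2,6,10,14,18-pentaen-1-ol | CC(C)=CCC/C(C)=C/CC/C(=C\CC/C(C)=C/CC/C(C)=C/CC/C(C)=C/CC/C(C)=C/Cc1cc(OCOC)ccc1OCOC)CO | intermediate
20 | (2E,6E,10E,14E,18E)-20-(2,5-dihydroxyphenyl)-2-[(3E)-4,8-dimethylnona-3,7-dienyl]-6,10,14,18-tetramethylicosa-2,6,10,14,18-pentaen-1-ol | CC(C)=CCC/C(C)=C/CC/C(=C\CC/C(C)=C/CC/C(C)=C/CC/C(C)=C/CC/C(C)=C/Cc1cc(O)ccc1O)CO | intermediate
21 | (Z)-ortho-quinone methide of 20 (O=C8a, C4a=C4 exocyclic, C3=C2 retained E, C6–OH) | CC(C)=CCC/C(C)=C/CC/C(=C\CC/C(C)=C/CC/C(C)=C/CC/C(C)=C/CC/C(C)=C/C=C1/C=C(O)C=CC1=O)CO | intermediate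
22 | (2S)-2-[(3E,7E,11E,15E,19E)-16-(hydroxymethyl)-4,8,12,20,24-pentamethylpentacosa-3,7,11,15,19,23-hexaenyl]-2-methyl-2H-chromen-6-ol | CC(C)=CCC/C(C)=C/CC/C(=C\CC/C(C)=C/CC/C(C)=C/CC/C(C)=C/CC[C@@]1(C)C=Cc2cc(O)ccc2O1)CO | target

**Count**
Total step count: 14. Longest linear sequence: 10 steps (steps 1, 3, 4, 5, 6, 7, 11, 12, 13, 14).

**Steps most likely to fail**

Step 14. No variant may accept the long, carboxylate-free substrate, facial control at C2 may be incomplete, or air may oxidise the hydroquinone to the quinone faster than the enzyme turns it over. The fallback sets out from 20 and uses known chemistry. Oxidation with Ag2O in Et2O should give the 2-polyprenyl-1,4-benzoquinone F1. Heating in pyridine should tautomerise it to the same quinone methide 21, which closes without facial control to the racemic chromenol F2. Preparative HPLC on a chiral stationary phase (cellulose tris(3,5-dimethylphenylcarbamate)) should then separate the S enantiomer, so the route is rejoined at 22.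

Step 4. Site selectivity among four trisubstituted alkenes may be poor, and over-oxidation to the enal may lower the yield further. The fallback sets out from 6 and replaces the oxidation by a terminal-selective degradation and sigmatropic rebuild:
- NBS in aqueous THF at 0 °C should give the terminal bromohydrin F3.
- K2CO3 in MeOH should close it to the terminal epoxide F4.
- Al(Oi-Pr)3 in refluxing toluene should isomerise the epoxide to the isopropenyl carbinol F5.
- Johnson–Claisen rearrangement with MeC(OEt)3 and catalytic propionic acid at 135 °C should pass through the mixed ketene acetal F6 and give the γ,δ-unsaturated ethyl ester F7. The chair transition state sets the E alkene and adds both extra carbons at once.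
- i-Bu2AlH at –78 °C should reduce the ester to aldehyde 11, where the route is rejoined; compounds 7, 8 and 9 are bypassed.

Step 10. Alkylation of the weakly nucleophilic stabilised ylide by an unactivated primary iodide may stall, or the iodide may be lost by elimination on prolonged heating. The fallback sets out from 15. Alkylation of the sodium salt of triethyl phosphonoacetate (NaH, DMSO, 60 °C) should give the α-substituted phosphonate F8. Horner–Wadsworth–Emmons reaction of F8 with 11 (NaH, THF, 0 °C → rt) should give the enoate. The E isomer would be separated from any Z isomer by chromatography, so the route is rejoined at 18.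

**Further compounds**
F1 | step 14 | 2-[(2E,6E,10E,14E,18E)-19-(hydroxymethyl)-3,7,11,15,23,27-hexamethyloctacosa-2,6,10,14,18,22,26-heptaenyl]-1,4-benzoquinone | CC(C)=CCC/C(C)=C/CC/C(=C\CC/C(C)=C/CC/C(C)=C/CC/C(C)=C/CC/C(C)=C/CC1=CC(=O)C=CC1=O)CO
F2 | step 14 | racemic chromenol (22 without defined configuration at C2) | CC(C)=CCC/C(C)=C/CC/C(=C\CC/C(C)=C/CC/C(C)=C/CC/C(C)=C/CCC1(C)C=Cc2cc(O)ccc2O1)CO
F3 | step 4 | terminal bromohydrin of 6 (tertiary OH, secondary Br, racemic) | CC(C)(O)C(Br)CC/C(C)=C/CC/C(C)=C/CC/C(C)=C/Cc1cc(OCOC)ccc1OCOC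
F4 | step 4 | terminal epoxide of 6 (racemic) | CC1(C)OC1CC/C(C)=C/CC/C(C)=C/CC/C(C)=C/Cc1cc(OCOC)ccc1OCOC
F5 | step 4 | isopropenyl carbinol (secondary allylic alcohol, racemic) | C=C(C)C(O)CC/C(C)=C/CC/C(C)=C/CC/C(C)=C/Cc1cc(OCOC)ccc1OCOC
F6 | step 4 | mixed ketene acetal of F5 (not isolated) | C=C(C)C(CC/C(C)=C/CC/C(C)=C/CC/C(C)=C/Cc1cc(OCOC)ccc1OCOC)OC(=C)OCC
F7 | step 4 | ethyl (4E,8E,12E,16E)-18-[2,5-bis(methoxymethoxy)phenyl]-4,8,12,16-tetramethyloctadeca-4,8,12,16-tetraenoate | CCOC(=O)CC/C(C)=C/CC/C(C)=C/CC/C(C)=C/CC/C(C)=C/Cc1cc(OCOC)ccc1OCOC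
F8 | step 10 | ethyl (5E)-2-(diethoxyphosphoryl)-6,10-dimethylundeca-5,9-dienoate | CC(C)=CCC/C(C)=C/CCC(C(=O)OCC)P(=O)(OCC)OCC
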